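**Plan**

- Retrosynthesis: the isovalerate C–O bond at C1' and the C3'–OH bond are cut first, which leads back to an oxirane across C2'–C3'. Its two C–O bonds are then cut to an alkene, followed by C1'–C2' (aldehyde plus isobutenyl metal), C6–CHO (aryl bromide) and the pyranone ring (Pechmann).
- Forward: the pyranone ring is fused onto 4-bromoresorcinol, the phenol is methylated, C6 is formylated and the C4 chain is joined at C1'–C2'. The oxirane is then closed on C2'–C3', the C1' hydroxyl is esterified and the oxirane is opened by water at C3'.
- Enabling feature: C2' (secondary carbinol) and C3' (dimethylcarbinol) are the two carbons of a Me2C=CH alkene next to the benzylic carbinol C1' on C6 of the coumarin ring. The C1' hydroxyl can therefore steer oxygen onto C2', and the methyl group cis to C1' fixes the reactive conformation.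
- Stereochemistry: C1' comes from catalyst control (alkenylzinc addition to the Si face of the aldehyde). C2' comes from C1' by 1,2-induction in the hydroxyl-directed epoxidation (threo). The C2'–O bond is not broken afterwards, which gives (1'R,2'S).

Key step: step 5

Remark: the side chain is numbered C1' (benzylic), C2', C3' (carrying both methyl groups). The CIP label of C1' changes from S in 9 to R in 10, 12 and 13 only because C2' outranks the aryl carbon once it bears oxygen; the spatial arrangement is unchanged.

**Route**

Step 1
Reactants: 1 4-bromoresorcinol; 2 DL-malic acid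
Product: 4 6-bromo-7-hydroxy-2H-chromen-2-one, via 3-oxopropanoic acid 3 (not isolated)
Conditions: conc. H2SO4, 100–110 °C; then ice-water
Reagents that add atoms: none
Why: Von Pechmann condensation: hot sulfuric acid decarbonylates malic acid to formylacetic acid, which attacks the only doubly activated, unflanked ring position of 1 (para to one hydroxyl, ortho to the other) and lactonises, so bromine ends at C6 and the free hydroxyl at C7.

Step 2
Reactants: 4 6-bromo-7-hydroxy-2H-chromen-2-one
Product: 5 6-bromo-7-methoxy-2H-chromen-2-one
Conditions: MeI, K2CO3, acetone, reflux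
Reagents that add atoms: iodomethane, CI
Why: Williamson ether synthesis: the acidic 7-hydroxyl is deprotonated by carbonate and methylated by SN2 on iodomethane, conditions under which the lactone stays closed.

Step 3
Reactants: 5 6-bromo-7-methoxy-2H-chromen-2-one
Product: 6 7-methoxy-2-oxo-2H-chromene-6-carbaldehyde
Conditions: Pd(OAc)2 (1 mol %), di(1-adamantyl)-n-butylphosphine (3 mol %), TMEDA (1 equiv), CO/H2 (1:1, 5 bar), toluene, 100 °C
Reagents that add atoms: carbon monoxide, [C-]#[O+]
Why: Palladium-catalysed reductive carbonylation (formylation) of an aryl bromide with synthesis gas: oxidative addition, CO insertion and hydrogenolysis of the acyl–palladium species should give the aldehyde while the amine takes up HBr, and neither the lactone nor the conjugated C3–C4 alkene is expected to react with this phosphine–palladium system.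

Step 4
Reactants: 6 7-methoxy-2-oxo-2H-chromene-6-carbaldehyde; 7 2-methylprop-1-enylmagnesium bromide (purchased solution)
Product: 9 (S)-6-(1-hydroxy-3-methylbut-2-en-1-yl)-7-methoxy-2H-chromen-2-one, via bis(2-methylprop-1-enyl)zinc 8 (not isolated)
Conditions: 7 (3 equiv), ZnCl2 (1.5 equiv), Et2O, 0 °C to rt; 1,4-dioxane, filtration of the magnesium salts, solvent switch to toluene; then (−)-MIB [(2S)-3-exo-morpholinoisoborneol, 10 mol %], 6, toluene–CH2Cl2, −10 to 0 °C; sat. aq. NH4Cl; chromatography on Et3N-deactivated silica
Reagents that add atoms: none
Why: Amino-alcohol-catalysed enantioselective 1,2-addition of an alkenylzinc reagent to an aryl aldehyde: the zinc aminoalkoxide formed from (−)-MIB activates both partners and delivers the alkenyl group to the Si face of the formyl group, which sets C1' as (S), while the salt-free diorganozinc neither attacks the lactone nor adds through a fast uncatalysed racemic pathway.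

Step 5
Reactants: 9 (S)-6-(1-hydroxy-3-methylbut-2-en-1-yl)-7-methoxy-2H-chromen-2-one
Product: 10 6-[(R)-[(2S)-3,3-dimethyloxiran-2-yl](hydroxy)methyl]-7-methoxy-2H-chromen-2-one (threo epoxy alcohol)
Conditions: mCPBA (1.2 equiv), solid NaHCO3, CH2Cl2, 0 °C
Reagents that add atoms: meta-chloroperoxybenzoic acid (mCPBA), OOC(=O)c1cccc(Cl)c1
Why: The peracid, hydrogen-bonded to the C1' hydroxyl in the non-coordinating solvent, passes its terminal oxygen to the C2'=C3' π bond through the concerted spiro (butterfly) transition state of the Prilezhaev epoxidation. The closest known reaction type is the hydroxyl-directed (Henbest) peracid epoxidation of secondary allylic alcohols that carry an alkene substituent cis to the carbinol, which is threo-selective. The oxirane closes in that single event by syn [2+1] addition, the C2'–O and C3'–O bonds forming together without an open intermediate. The new stereocentre C2' is set by C1' (1,2-induction): the C3' methyl group cis to C1' forces the C1'–H bond into the alkene plane to avoid allylic 1,3-strain, the hydroxyl then lies over one face and delivers oxygen there, so (S)-9 should give the (2S)-oxirane, i.e. the threo (1'R,2'S) epoxy alcohol. The step needs threo over erythro face selectivity, secured by this A(1,3)-locked hydrogen-bonded geometry, and site selectivity for the electron-rich trisubstituted alkene over the electron-poor, lactone-conjugated C3–C4 alkene, which peracids do not attack under these conditions. The bicarbonate buffer keeps 3-chlorobenzoic acid from ionising the benzylic allylic carbinol or opening the tertiary oxirane terminus.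

Step 6
Reactants: 10 6-[(R)-[(2S)-3,3-dimethyloxiran-2-yl](hydroxy)methyl]-7-methoxy-2H-chromen-2-one; 11 3-methylbutanoic (isovaleric) anhydride
Product: 12 (R)-[(2S)-3,3-dimethyloxiran-2-yl](7-methoxy-2-oxo-2H-chromen-6-yl)methyl 3-methylbutanoate
Conditions: 11 (1.5 equiv), Et3N, DMAP (10 mol %), CH2Cl2, 0 °C to rt
Reagents that add atoms: none
Why: DMAP-catalysed acyl transfer from the anhydride (Steglich-type acylation of an alcohol) esterifies the only hydroxyl group with retention at C1', and the chloride-free basic medium leaves the oxirane and the lactone intact.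

Step 7
Reactants: 12 (R)-[(2S)-3,3-dimethyloxiran-2-yl](7-methoxy-2-oxo-2H-chromen-6-yl)methyl 3-methylbutanoate
Product: 13 (1R,2S)-2,3-dihydroxy-1-(7-methoxy-2-oxo-2H-chromen-6-yl)-3-methylbutyl 3-methylbutanoate (CNP0263682.1)
Conditions: HClO4 (5 mol %), THF–H2O (3:1), 0 °C
Reagents that add atoms: water, O
Why: Acid-catalysed epoxide hydrolysis: the protonated oxirane opens in a borderline SN1 fashion at the tertiary carbon C3', where water enters, so the C2'–O bond is never broken, C2' keeps its (S) configuration and the threo (1'R,2'S) diol monoester should result.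

**Compound list**

1 | 4-bromoresorcinol (4-bromobenzene-1,3-diol) | Oc1ccc(Br)c(O)c1 | starting material
2 | DL-malic acid | OC(CC(O)=O)C(O)=O | starting material
3 | 3-oxopropanoic acid (formylacetic acid) | O=CCC(O)=O | intermediate
4 | 6-bromo-7-hydroxy-2H-chromen-2-one | Oc1cc2oc(=O)ccc2cc1Br | intermediate
5 | 6-bromo-7-methoxy-2H-chromen-2-one | COc1cc2oc(=O)ccc2cc1Br | intermediate
6 | 7-methoxy-2-oxo-2H-chromene-6-carbaldehyde | COc1cc2oc(=O)ccc2cc1C=O | intermediate
7 | 2-methylprop-1-enylmagnesium bromide | CC(C)=C[Mg]Br | starting material
8 | bis(2-methylprop-1-enyl)zinc | CC(C)=C[Zn]C=C(C)C | intermediate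
9 | (S)-6-(1-hydroxy-3-methylbut-2-en-1-yl)-7-methoxy-2H-chromen-2-one | COc1cc2oc(=O)ccc2cc1[C@@H](O)C=C(C)C | intermediate
10 | 6-[(R)-[(2S)-3,3-dimethyloxiran-2-yl](hydroxy)methyl]-7-methoxy-2H-chromen-2-one | COc1cc2oc(=O)ccc2cc1[C@@H](O)[C@@H]1OC1(C)C | intermediate
11 | 3-methylbutanoic anhydride (isovaleric anhydride) | CC(C)CC(=O)OC(=O)CC(C)C | starting material
12 | (R)-[(2S)-3,3-dimethyloxiran-2-yl](7-methoxy-2-oxo-2H-chromen-6-yl)methyl 3-methylbutanoate | COc1cc2oc(=O)ccc2cc1[C@@H](OC(=O)CC(C)C)[C@@H]1OC1(C)C | intermediate
13 | (1R,2S)-2,3-dihydroxy-1-(7-methoxy-2-oxo-2H-chromen-6-yl)-3-methylbutyl 3-methylbutanoate | COc1cc2oc(=O)ccc2cc1[C@@H](OC(=O)CC(C)C)[C@H](O)C(C)(C)O | target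

**Step count and risks**

Total step count: 7. Longest linear sequence: 7 steps (1 to 13).

Steps most likely to fail:

1. Step 4. The enantioselectivity could be eroded by an uncatalysed or magnesium-salt-promoted background addition, and the hindered β,β-disubstituted alkenyl group could transfer slowly. Fallback, setting out from 6 and returning at 9:
   - A Nozaki–Hiyama–Kishi coupling of 6 with 1-bromo-2-methylpropene (CrCl2, cat. NiCl2, DMF) should give racemic 6-(1-hydroxy-3-methylbut-2-en-1-yl)-7-methoxy-2H-chromen-2-one F1.
   - Oxidation with activated MnO2 in CH2Cl2 should give the enone 7-methoxy-6-(3-methylbut-2-enoyl)-2H-chromen-2-one F2.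
   - A Corey–Bakshi–Shibata reduction of F2 with the oxazaborolidine antipode that delivers hydride to the Re face of the ketone should then give 9. The appropriate handedness of Me-CBS depends on whether the s-cis dimethylvinyl arm acts as the larger group; the sense would be confirmed by Mosher ester analysis.

2. Step 7. While positive charge builds at C3', the C1' ester carbonyl could participate and transfer the acyl group to a neighbouring oxygen. The acyl group could also migrate from O1' to O2' in the product, and a hydride shift or elimination could compete with capture by water. Fallback, setting out from 10 and returning at 13: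
   - The oxirane of 10 is converted before acylation into a dioxolane with acetone and catalytic BF3·OEt2 at 0 °C (carbonyl oxygen attacks C3', the C2'–O bond is kept), which should give (R)-(7-methoxy-2-oxo-2H-chromen-6-yl)[(4S)-2,2,5,5-tetramethyl-1,3-dioxolan-4-yl]methanol F3.
   - Acylation with 11, Et3N and DMAP should give (R)-(7-methoxy-2-oxo-2H-chromen-6-yl)[(4S)-2,2,5,5-tetramethyl-1,3-dioxolan-4-yl]methyl 3-methylbutanoate F4.
   - Acetal hydrolysis in aqueous acetic acid, which proceeds at the acetal carbon and not at C3', should release 13.

3. Step 3. The aryl–palladium intermediate could undergo hydrodebromination, or the pyranone double bond could be partly saturated under synthesis gas. Fallback, setting out from 5 and returning at 6: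
   - A Suzuki–Miyaura coupling of 5 with potassium vinyltrifluoroborate (PdCl2(dppf), Et3N, n-PrOH, reflux) should give 6-ethenyl-7-methoxy-2H-chromen-2-one F5.
   - A Lemieux–Johnson cleavage (cat. OsO4, NaIO4, 2,6-lutidine, dioxane–H2O) should cut the electron-rich styrene-type alkene in preference to the lactone-conjugated one and give 6.

Further compounds
F1 | step 4 | racemic 6-(1-hydroxy-3-methylbut-2-en-1-yl)-7-methoxy-2H-chromen-2-one | COc1cc2oc(=O)ccc2cc1C(O)C=C(C)C
F2 | step 4 | 7-methoxy-6-(3-methylbut-2-enoyl)-2H-chromen-2-one | COc1cc2oc(=O)ccc2cc1C(=O)C=C(C)C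
F3 | step 7 | (R)-(7-methoxy-2-oxo-2H-chromen-6-yl)[(4S)-2,2,5,5-tetramethyl-1,3-dioxolan-4-yl]methanol | COc1cc2oc(=O)ccc2cc1[C@@H](O)[C@@H]1OC(C)(C)OC1(C)C
F4 | step 7 | (R)-(7-methoxy-2-oxo-2H-chromen-6-yl)[(4S)-2,2,5,5-tetramethyl-1,3-dioxolan-4-yl]methyl 3-methylbutanoate | COc1cc2oc(=O)ccc2cc1[C@@H](OC(=O)CC(C)C)[C@@H]1OC(C)(C)OC1(C)C
F5 | step 3 | 6-ethenyl-7-methoxy-2H-chromen-2-one | COc1cc2oc(=O)ccc2cc1C=C
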